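## Retrosynthetic overview

- Target: ring A (C1 OH, C2 Br, C3 H, C4 Br, C5 H, C6 O‑aryl) is joined through the C6 oxygen to ring B (C1′ O, C2′ H, C3′–C5′ Br, C6′ OH). In ring A the C3–C4 bond lies opposite the oxygen-bearing C1–C6 edge, so C3=C4 can be the alkene formed by ring-closing metathesis of an open chain in which C1 is a ketone and C6 already carries the aryl ether.
- Disconnections, backwards: ring B O–CH3 (BBr3); ring A C2–Br and C4–Br (ortho and para to the C1 hydroxyl); dehydrogenation of a 6‑aryloxycyclohex‑3‑enone; C3=C4 by metathesis of a 5‑aryloxyocta‑1,7‑dien‑4‑one.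
- Dienone: the C2–C3 allyl unit comes from allylmagnesium bromide and a Weinreb amide; the C6–O bond comes from SN2 of the ring B phenol on methyl 2‑bromopent‑4‑enoate.
- Ring B phenol: 2‑(benzyloxy)phenol is tribrominated under direction of its free hydroxyl, O‑methylated and debenzylated, so that the methyl ether sits on the bromine-flanked oxygen.
- Ring order: ring B is bought as an arene and functionalised first (steps 1–3); ring A is closed in step 7 and aromatised in step 8.

Key step: step 7

Remark on the chemistry: the target is achiral. The single stereocentre of compounds 5–11 (the carbon that becomes C6 of ring A) is carried as the racemate and disappears on aromatisation, so no stereocontrol is required.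

## Route

Step 1
Reactants: 1 2‑(benzyloxy)phenol
Product: 2 6‑(benzyloxy)‑2,3,4‑tribromophenol
Conditions: Br2 (3.05 equiv), NaOAc (3.3 equiv), AcOH, 15 °C → rt; then aq. Na2S2O3
Reagents that add atoms: bromine, BrBr
Why: Electrophilic aromatic bromination in which the free hydroxyl directs to its ortho and para carbons and the benzyl ether to its para carbon, the pattern known for 2‑alkoxyphenols, leaving only the carbon next to the benzyloxy group unsubstituted, while acetate buffers the HBr that would otherwise cleave the benzyl ether.

Step 2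
Reactants: 2 6‑(benzyloxy)‑2,3,4‑tribromophenol
Product: 3 1‑(benzyloxy)‑3,4,5‑tribromo‑2‑methoxybenzene
Conditions: MeI (1.5 equiv), K2CO3 (2 equiv), DMF, rt → 40 °C
Reagents that add atoms: iodomethane, CI
Why: Williamson O‑methylation of the acidic, bromine-flanked phenoxide, which fixes the methyl ether on the oxygen that must stay protected until the last step.

Step 3
Reactants: 3 1‑(benzyloxy)‑3,4,5‑tribromo‑2‑methoxybenzene
Product: 4 3,4,5‑tribromo‑2‑methoxyphenol
Conditions: BCl3 (2 equiv), C6HMe5 (3 equiv), CH2Cl2, −78 °C; then H2O
Reagents that add atoms: none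
Why: Lewis acid debenzylation with a cation scavenger, in which the benzyl–oxygen bond should ionise at −78 °C while the aryl methyl ether and the aryl bromides (which would not survive hydrogenolysis over palladium) are left alone.

Step 4
Reactants: 4 3,4,5‑tribromo‑2‑methoxyphenol; 5 methyl 2‑bromopent‑4‑enoate (racemic)
Product: 6 methyl 2‑(3,4,5‑tribromo‑2‑methoxyphenoxy)pent‑4‑enoate (racemic)
Conditions: K2CO3 (1.5 equiv), DMF, rt → 50 °C
Reagents that add atoms: none
Why: Williamson ether synthesis by SN2 attack of the phenoxide at the activated α‑carbon of the bromo ester; the new stereocentre is racemic, which is immaterial because it is destroyed in step 8.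

Step 5
Reactants: 6 methyl 2‑(3,4,5‑tribromo‑2‑methoxyphenoxy)pent‑4‑enoate
Product: 7 N‑methoxy‑N‑methyl‑2‑(3,4,5‑tribromo‑2‑methoxyphenoxy)pent‑4‑enamide (racemic)
Conditions: MeNH(OMe)·HCl (3 equiv), AlMe3 (3 equiv, 2 M in toluene), CH2Cl2, 0 °C → rt; then 1 M HCl, 0 °C
Reagents that add atoms: N,O‑dimethylhydroxylamine hydrochloride, CNOC.Cl
Why: Weinreb amide formation by aluminium amide aminolysis of the ester, chosen over magnesium amide conditions so that the aryl bromides cannot undergo halogen–metal exchange.

Step 6
Reactants: 7 N‑methoxy‑N‑methyl‑2‑(3,4,5‑tribromo‑2‑methoxyphenoxy)pent‑4‑enamide; 8 allylmagnesium bromide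
Product: 10 5‑(3,4,5‑tribromo‑2‑methoxyphenoxy)octa‑1,7‑dien‑4‑one (racemic), via bromomagnesium hemiaminal chelate 9 (not isolated)
Conditions: allylMgBr (1.2 equiv, 1 M in Et2O), THF, −78 °C; then 1 M HCl, −78 → 0 °C; quick filtration through deactivated silica, used at once
Reagents that add atoms: none
Why: Weinreb ketone synthesis, in which one allyl group adds to give the chelated tetrahedral adduct 9 that should persist at −78 °C and release the β,γ‑unsaturated ketone only on the cold acidic quench, so that over-addition and base-induced conjugation are avoided and the aryl bromides, which do not exchange with an allyl Grignard reagent at this temperature, are kept.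

Step 7
Reactants: 10 5‑(3,4,5‑tribromo‑2‑methoxyphenoxy)octa‑1,7‑dien‑4‑one
Product: 11 6‑(3,4,5‑tribromo‑2‑methoxyphenoxy)cyclohex‑3‑en‑1‑one (racemic)
Conditions: second-generation Grubbs catalyst RuCl2(=CHPh)(H2IMes)(PCy3) (5 mol %), 1,4‑benzoquinone (10 mol %), CH2Cl2 (0.01 M), 40 °C
Reagents that add atoms: none
Why: Ring-closing olefin metathesis by the metallacyclobutane mechanism: the ruthenium benzylidene exchanges with one terminal alkene to give a ruthenium alkylidene, which undergoes [2+2] cycloaddition with the second terminal alkene and cycloreversion to expel ethene and form the C3=C4 bond of ring A. The closest known reaction type is the metathesis of acyclic dienones to cyclohexenones that are then tautomerised or dehydrogenated to phenols. Ring A is closed as a six-membered carbocycle by joining the two inner alkene carbons of a 1,7‑diene, the most favourable ring size for this reaction, and the loss of volatile ethene drives it. No stereocentre is created, and the racemic aryloxy-bearing carbon is untouched and disappears in step 8. There is no regiochemical alternative, so the selectivity needed is metathesis over ruthenium hydride-mediated migration of the allyl ketone double bond into conjugation; two unhindered monosubstituted alkenes that close fast, high dilution, moderate temperature and benzoquinone as a hydride trap should secure it. The ketone, both ethers and the three aryl bromides are inert to the catalyst.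

Step 8
Reactants: 11 6‑(3,4,5‑tribromo‑2‑methoxyphenoxy)cyclohex‑3‑en‑1‑one
Product: 12 2‑(3,4,5‑tribromo‑2‑methoxyphenoxy)phenol
Conditions: DDQ (1.2 equiv), TsOH·H2O (10 mol %), 1,4‑dioxane, 80 °C
Reagents that add atoms: none
Why: Quinone dehydrogenation, in which acid-catalysed enolisation of the β,γ‑unsaturated ketone gives a cyclohexadienol, DDQ abstracts the allylic hydride and proton loss delivers the phenol, the ring being only one oxidation level below aromatic.

Step 9
Reactants: 12 2‑(3,4,5‑tribromo‑2‑methoxyphenoxy)phenol
Product: 14 2,4‑dibromo‑6‑(3,4,5‑tribromo‑2‑methoxyphenoxy)phenol, via ortho‑bromophenol 13 (not isolated)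
Conditions: NBS (2.05 equiv), iPr2NH (10 mol %), CH2Cl2, 0 °C → rt
Reagents that add atoms: N‑bromosuccinimide, O=C1CCC(=O)N1Br
Why: Electrophilic aromatic bromination with amine-mediated ortho delivery, in which the first bromine should enter ortho to the hydroxyl (C2) through the hydrogen-bonded N‑bromoamine and the second para to the hydroxyl (C4), the most activated site left, while ring B, deactivated by three bromines and with its only free carbon flanked by bromine and the ether oxygen, does not react.

Step 10
Reactants: 14 2,4‑dibromo‑6‑(3,4,5‑tribromo‑2‑methoxyphenoxy)phenol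
Product: 15 2,4‑dibromo‑6‑(3,4,5‑tribromo‑2‑hydroxyphenoxy)phenol (target)
Conditions: BBr3 (3 equiv), CH2Cl2, −78 → 0 °C; then H2O
Reagents that add atoms: none
Why: Lewis acid O‑demethylation of the aryl methyl ether, in which bromide attacks the methyl group of the boron-complexed ether, under conditions to which the diaryl ether and the aryl bromides are stable.

## Compound list

1 | 2‑(benzyloxy)phenol | Oc1ccccc1OCc1ccccc1 | starting material
2 | 6‑(benzyloxy)‑2,3,4‑tribromophenol | Oc1c(Br)c(Br)c(Br)cc1OCc1ccccc1 | intermediate
3 | 1‑(benzyloxy)‑3,4,5‑tribromo‑2‑methoxybenzene | COc1c(Br)c(Br)c(Br)cc1OCc1ccccc1 | intermediate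
4 | 3,4,5‑tribromo‑2‑methoxyphenol | COc1c(Br)c(Br)c(Br)cc1O | intermediate
5 | methyl 2‑bromopent‑4‑enoate (racemic) | COC(=O)C(Br)CC=C | starting material
6 | methyl 2‑(3,4,5‑tribromo‑2‑methoxyphenoxy)pent‑4‑enoate (racemic) | COC(=O)C(CC=C)Oc1cc(Br)c(Br)c(Br)c1OC | intermediate
7 | N‑methoxy‑N‑methyl‑2‑(3,4,5‑tribromo‑2‑methoxyphenoxy)pent‑4‑enamide (racemic) | CON(C)C(=O)C(CC=C)Oc1cc(Br)c(Br)c(Br)c1OC | intermediate
8 | allylmagnesium bromide | C=CC[Mg]Br | starting material
9 | bromomagnesium alkoxide of the tetrahedral adduct of 7 and 8 (chelated hemiaminal, not isolated) | C=CCC(O[Mg]Br)(N(C)OC)C(CC=C)Oc1cc(Br)c(Br)c(Br)c1OC | intermediate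
10 | 5‑(3,4,5‑tribromo‑2‑methoxyphenoxy)octa‑1,7‑dien‑4‑one (racemic) | C=CCC(=O)C(CC=C)Oc1cc(Br)c(Br)c(Br)c1OC | intermediate
11 | 6‑(3,4,5‑tribromo‑2‑methoxyphenoxy)cyclohex‑3‑en‑1‑one (racemic) | O=C1CC=CCC1Oc1cc(Br)c(Br)c(Br)c1OC | intermediate
12 | 2‑(3,4,5‑tribromo‑2‑methoxyphenoxy)phenol | Oc1ccccc1Oc1cc(Br)c(Br)c(Br)c1OC | intermediate
13 | 2‑bromo‑6‑(3,4,5‑tribromo‑2‑methoxyphenoxy)phenol (not isolated) | Oc1c(Br)cccc1Oc1cc(Br)c(Br)c(Br)c1OC | intermediate
14 | 2,4‑dibromo‑6‑(3,4,5‑tribromo‑2‑methoxyphenoxy)phenol | Oc1c(Br)cc(Br)cc1Oc1cc(Br)c(Br)c(Br)c1OC | intermediate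
15 | 2,4‑dibromo‑6‑(3,4,5‑tribromo‑2‑hydroxyphenoxy)phenol | Oc1c(Br)cc(Br)cc1Oc1cc(Br)c(Br)c(Br)c1O | target

## Summary

Total step count: 10. Longest linear sequence: 10 steps (1 → 15); compounds 5 and 8 are bought and enter in steps 4 and 6.

Steps most likely to fail:

**Step 7 (ring-closing metathesis).** Ruthenium hydride species formed as the catalyst decays may move the allyl ketone double bond into conjugation faster than the ring closes. The isomerised diene would then close to a five-membered enone with loss of propene or oligomerise, and chelation of the ketone oxygen to the alkylidene may slow turnover further. The fallback gives up metathesis for the classical assembly of 2‑aryloxyphenols; it sets out from 4 and comes back at 12. Nucleophilic aromatic substitution of 2‑fluorobenzaldehyde by the phenoxide of 4 (K2CO3, DMF, 120 °C) should give 2‑(3,4,5‑tribromo‑2‑methoxyphenoxy)benzaldehyde F1. Baeyer–Villiger oxidation with mCPBA in CH2Cl2 should give 2‑(3,4,5‑tribromo‑2‑methoxyphenoxy)phenyl formate F2, and methanolysis (K2CO3, MeOH, rt) should give 12, after which steps 9 and 10 follow unchanged.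

**Step 8 (dehydrogenation).** Hydride abstraction may be slow if enolisation is limiting, acid may conjugate the alkene to the less reactive cyclohex‑2‑enone, and excess quinone may oxidise the electron-rich phenol as it forms. The fallback replaces hydride abstraction by halogenation and elimination; it sets out from 11 and comes back at 12. Addition of Br2 (1 equiv, CH2Cl2, −78 °C) across the ring alkene should give 4,5‑dibromo‑2‑(3,4,5‑tribromo‑2‑methoxyphenoxy)cyclohexan‑1‑one F3 as a mixture of diastereomers. Double dehydrobromination with Li2CO3 and LiBr in DMF at 110 °C should give the cyclohexadienone, which tautomerises to 12.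

**Step 6 (allyl ketone formation).** The tetrahedral adduct may collapse early and take up a second allyl group, and the β,γ double bond may migrate into conjugation during quench or purification, so that the diene no longer closes to a six-membered ring. The fallback never makes the allyl ketone and closes the ring at the carbinol level; it sets out from 7 and comes back at 11. Reduction of 7 with iBu2AlH (THF, −78 °C) should give 2‑(3,4,5‑tribromo‑2‑methoxyphenoxy)pent‑4‑enal F4. Addition of 8 at −78 °C should give 5‑(3,4,5‑tribromo‑2‑methoxyphenoxy)octa‑1,7‑dien‑4‑ol F5 as a diastereomer mixture of no consequence. Ring-closing metathesis with RuCl2(=CHPh)(H2IMes)(PCy3) in CH2Cl2 at 40 °C should give 6‑(3,4,5‑tribromo‑2‑methoxyphenoxy)cyclohex‑3‑en‑1‑ol F6, whose homoallylic alcohol cannot conjugate. Oxidation with Dess–Martin periodinane buffered with NaHCO3 in CH2Cl2 should give 11.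

## Further compounds

F1 | step 7 | 2‑(3,4,5‑tribromo‑2‑methoxyphenoxy)benzaldehyde | O=Cc1ccccc1Oc1cc(Br)c(Br)c(Br)c1OC
F2 | step 7 | 2‑(3,4,5‑tribromo‑2‑methoxyphenoxy)phenyl formate | O=COc1ccccc1Oc1cc(Br)c(Br)c(Br)c1OC
F3 | step 8 | 4,5‑dibromo‑2‑(3,4,5‑tribromo‑2‑methoxyphenoxy)cyclohexan‑1‑one (mixture of diastereomers) | O=C1CC(Br)C(Br)CC1Oc1cc(Br)c(Br)c(Br)c1OC
F4 | step 6 | 2‑(3,4,5‑tribromo‑2‑methoxyphenoxy)pent‑4‑enal (racemic) | O=CC(CC=C)Oc1cc(Br)c(Br)c(Br)c1OC
F5 | step 6 | 5‑(3,4,5‑tribromo‑2‑methoxyphenoxy)octa‑1,7‑dien‑4‑ol (mixture of diastereomers) | C=CCC(O)C(CC=C)Oc1cc(Br)c(Br)c(Br)c1OC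
F6 | step 6 | 6‑(3,4,5‑tribromo‑2‑methoxyphenoxy)cyclohex‑3‑en‑1‑ol (mixture of diastereomers) | OC1CC=CCC1Oc1cc(Br)c(Br)c(Br)c1OC
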